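**Plan**

- Ring numbering of the target: C1 (OH), C2 (H), C3 (heptadecyl), C4 (OMe), C5 (OMe), C6 (H). The meta oxygens on C1 and C5, the chain on C3 and the unsubstituted C2 between them mark a resorcylate that has lost its carboxyl. The benzene ring can therefore be folded from a linear stearoyl-plus-three-acetate chain whose carbon next to the starter carbonyl already carries the C4 oxygen as a methoxy group.
- Retrosynthesis: put a CO2Me back on C2, remove the methyl from O–C5, then cut the ring bond C2–C3 (aldol condensation in reverse) to open-chain methyl 6-methoxy-3,5,7-trioxotetracosanoate. The chain is then cut between chain atoms C6/C7 and C4/C5 (two polyanion acylations).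
- Forward: the acetoacetate dianion is acylated with methyl methoxyacetate (chain C1–C6). The trianion of that diketo ester is acylated at C6 with the N-methoxy-N-methylamide of stearic acid (C7–C24). The only ring closes in step 4, followed by para-selective O-methylation and saponification with decarboxylation.
- Stereochemistry: the target has no stereocenter. The centres that appear at chain C6 and in the cyclic aldol adduct are uncontrolled and vanish on aromatization.

Key step: step 4

Remark: the polycarbonyl compounds are drawn as keto tautomers although they are largely enolized, and the polyanions are drawn as lithium enolates.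

**Route**

Step 1
Reactants: 1 methyl acetoacetate; 2 methyl methoxyacetate
Product: 4 methyl 6-methoxy-3,5-dioxohexanoate, via dilithium dienolate 3 (not isolated)
Conditions: 1 (2.1 equiv), LiN(iPr)2 (4.2 equiv), THF, 0 °C; then 2 (1.0 equiv), −78 to 0 °C; cold 1 M HCl
Reagents that add atoms: none
Why: Claisen-type γ-acylation of the acetoacetate dianion, in which the terminal carbanion of 3 is the more nucleophilic site and attacks the activated α-alkoxy ester, while a second equivalent of 3 is consumed as base because 4 is more acidic than 1, as is usual for this reaction.

Step 2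
Reactants: 5 octadecanoyl chloride
Product: 6 N-methoxy-N-methyloctadecanamide
Conditions: MeNHOMe·HCl, K2CO3, t-BuOMe/H2O, 0 °C to rt
Reagents that add atoms: N,O-dimethylhydroxylamine hydrochloride, CNOC.Cl
Why: Schotten–Baumann acylation of the hydroxylamine gives an acyl donor that accepts a carbon nucleophile only once and whose α-hydrogens are far less acidic than those of methyl octadecanoate, so the basic trianion of step 3 should not simply enolize it.

Step 3
Reactants: 4 methyl 6-methoxy-3,5-dioxohexanoate; 6 N-methoxy-N-methyloctadecanamide
Product: 8 methyl 6-methoxy-3,5,7-trioxotetracosanoate, via trilithium trienolate 7 (not isolated)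
Conditions: LiN(iPr)2 (3.3 equiv), THF, −78 to 0 °C; then 6 (0.9 equiv), 0 °C to rt; cold aq. HCl to pH 4
Reagents that add atoms: none
Why: Claisen-type C-acylation of a 3,5-diketo ester trianion, in which the last-formed and least stabilized carbanion (the methoxy-bearing C6 of 7, an α-alkoxy enolate of the kind LiN(iPr)2 forms routinely) is the most nucleophilic site and adds to the amide, whose lithium-chelated adduct collapses only on work-up so that the acidic C6–H of 8 never meets unreacted 7.

Step 4
Reactants: 8 methyl 6-methoxy-3,5,7-trioxotetracosanoate
Product: 10 methyl 6-heptadecyl-2,4-dihydroxy-5-methoxybenzoate, via cyclic aldol adduct 9 (not isolated)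
Conditions: Cs2CO3 (2 equiv), MeOH, 0 °C to rt; then HCl in MeOH, rt
Reagents that add atoms: none
Why: Carbonate reversibly deprotonates the chain, the carbanion at chain C2 (between the ester and the C3 ketone) adds to the C7 ketone to give carbinol 9, and acid then removes water while the C3 and C5 carbonyls enolize, so that the chain C2–C7 bond becomes the ring bond between the ester-bearing and the heptadecyl-bearing carbons (C2–C3 of the target). The closest known reaction type is the biomimetic intramolecular aldol condensation of 3,5,7-triketo esters to 6-substituted 2,4-dihydroxybenzoates. The six-membered ring closes in a 6-exo-trig mode at the ketone carbon, allowed for the C2 carbanion whether it is described as enolexo (ester enolate) or enolendo (C3 ketone enolate). No stereocenter is set, since C6 of 8 and the three sp3 centres of 9 all become aromatic carbons. The selectivity required is aldol closure C2 to C7 over Claisen closure C6 to C1 and over lactonization to pyranones; the C6 methoxy group secures it, because the Claisen product would be a 2-acyl-2-methoxycyclohexanetrione that cannot aromatize and reverts to 8, whereas dehydration of 9 is irreversible. The methoxy group also lowers the enol content of the C5/C7 diketone and so keeps C7 electrophilic, while the more stabilized carbanions at C4 and C6 can close no six-membered aldol ring and only act as reservoirs.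

Step 5
Reactants: 10 methyl 6-heptadecyl-2,4-dihydroxy-5-methoxybenzoate
Product: 11 methyl 6-heptadecyl-2-hydroxy-4,5-dimethoxybenzoate
Conditions: MeI (1.1 equiv), K2CO3 (1.1 equiv), acetone, rt to 40 °C
Reagents that add atoms: iodomethane, CI
Why: Williamson ether synthesis under substrate control, since the hydroxyl para to the ester is the more acidic and is free whereas the ortho hydroxyl is held in a hydrogen bond to the ester carbonyl, so one equivalent of MeI should methylate only the para oxygen, as is general for 2,4-dihydroxybenzoates.

Step 6
Reactants: 11 methyl 6-heptadecyl-2-hydroxy-4,5-dimethoxybenzoate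
Product: 13 3-heptadecyl-4,5-dimethoxyphenol, via carboxylic acid 12 (not isolated)
Conditions: KOH (10 equiv), EtOH/H2O, reflux, argon; then aq. HCl to pH 1, 80 °C
Reagents that add atoms: none
Why: Saponification of the salicylate ester followed by acid-promoted protodecarboxylation, which should be easy because the carboxyl-bearing carbon of 12 lies ortho to a hydroxyl and para to a methoxy group and is crowded by two ortho substituents, as in other 6-alkyl-2,4-dioxygenated benzoic acids.

**Compound list**

1 | methyl acetoacetate (methyl 3-oxobutanoate) | CC(=O)CC(=O)OC | starting material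
2 | methyl methoxyacetate | COCC(=O)OC | starting material
3 | dilithium dienolate of methyl acetoacetate (C2,C4-dianion) | C=C(O[Li])C=C(O[Li])OC | intermediate
4 | methyl 6-methoxy-3,5-dioxohexanoate | COCC(=O)CC(=O)CC(=O)OC | intermediate
5 | octadecanoyl chloride (stearoyl chloride) | CCCCCCCCCCCCCCCCCC(=O)Cl | starting material
6 | N-methoxy-N-methyloctadecanamide | CCCCCCCCCCCCCCCCCC(=O)N(C)OC | intermediate
7 | trilithium trienolate of methyl 6-methoxy-3,5-dioxohexanoate (C2,C4,C6-trianion) | COC=C(O[Li])C=C(O[Li])C=C(O[Li])OC | intermediate
8 | methyl 6-methoxy-3,5,7-trioxotetracosanoate (racemic at C6, labile) | CCCCCCCCCCCCCCCCCC(=O)C(OC)C(=O)CC(=O)CC(=O)OC | intermediate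
9 | methyl 2-heptadecyl-2-hydroxy-3-methoxy-4,6-dioxocyclohexane-1-carboxylate (mixture of diastereomers) | CCCCCCCCCCCCCCCCCC1(O)C(OC)C(=O)CC(=O)C1C(=O)OC | intermediate
10 | methyl 6-heptadecyl-2,4-dihydroxy-5-methoxybenzoate | CCCCCCCCCCCCCCCCCc1c(OC)c(O)cc(O)c1C(=O)OC | intermediate
11 | methyl 6-heptadecyl-2-hydroxy-4,5-dimethoxybenzoate | CCCCCCCCCCCCCCCCCc1c(OC)c(OC)cc(O)c1C(=O)OC | intermediate
12 | 6-heptadecyl-2-hydroxy-4,5-dimethoxybenzoic acid | CCCCCCCCCCCCCCCCCc1c(OC)c(OC)cc(O)c1C(=O)O | intermediate
13 | 3-heptadecyl-4,5-dimethoxyphenol | CCCCCCCCCCCCCCCCCc1cc(O)cc(OC)c1OC | target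

**Step count and risks**

Total steps: 6. Longest linear sequence: 5 (steps 1, 3, 4, 5, 6; step 2 is a one-step side branch).

Steps most likely to fail:

Step 3. The third deprotonation at the methoxy-bearing carbon may be incomplete, or the strongly basic trianion may take a proton from 6 instead of adding to it, so that 4 is returned. The fallback makes the C6–C7 bond before the methoxy group is present and introduces the oxygen afterwards; it sets out from 6 and rejoins the route at 8. Commercial 2,2,6-trimethyl-4H-1,3-dioxin-4-one is deprotonated with LiN(SiMe3)2 and acylated with acetyl chloride to 2,2-dimethyl-6-(2-oxopropyl)-4H-1,3-dioxin-4-one F1. Its dianion (LiN(iPr)2, 2 equiv, THF, −78 °C) is acylated at the terminal methyl by 6 to give 6-(2,4-dioxohenicosyl)-2,2-dimethyl-4H-1,3-dioxin-4-one F2, in which the β-keto ester end is masked and the only methylene between two free ketones is the future chain C6. Diazo transfer at that methylene with 4-acetamidobenzenesulfonyl azide and Et3N in MeCN gives 6-(3-diazo-2,4-dioxohenicosyl)-2,2-dimethyl-4H-1,3-dioxin-4-one F3. O–H insertion into methanol catalysed by Rh2(OAc)4 then gives 6-(3-methoxy-2,4-dioxohenicosyl)-2,2-dimethyl-4H-1,3-dioxin-4-one F4. Heating F4 with methanol in toluene at 110 °C expels acetone, and the acylketene is trapped as the methyl ester 8.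

Step 4. The enol oxygen may lactonize onto the methyl ester to give a pyranone, or methoxide may cleave the chain at the methoxy-bearing carbon (retro-Claisen) before the aldol ring closes. The fallback closes the same C2–C7 bond with the ester locked in a ring; it sets out from 6, follows the sequence above as far as F4, and rejoins the route at 10. F4 is treated with Et3N in CH2Cl2 at rt, conditions under which diketo-dioxinones undergo the same aldol condensation and aromatization, to give 5-heptadecyl-7-hydroxy-6-methoxy-2,2-dimethyl-4H-1,3-benzodioxin-4-one F5. The dioxinone carbonyl cannot lactonize or act as a Claisen acceptor, and no alkoxide is present. Catalytic NaOMe in MeOH then opens the benzodioxinone with loss of acetone to the methyl ester 10.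

Step 6. Hydrolysis may stall at the doubly ortho-flanked carbonyl, and the electron-rich phenolate may be oxidized in hot alkali. The fallback cleaves the ester at the O–CH3 bond instead of at the carbonyl; it sets out from 11 and rejoins the route at 12. LiI in refluxing pyridine under argon attacks the ester methyl group in an SN2 reaction, which is indifferent to crowding at the carbonyl and needs no hydroxide, to give the lithium salt of the acid. Acidification delivers 12, which loses CO2 on warming as in step 6 to give 13. No new compound arises.

**Further compounds**

F1 | step 3 | 2,2-dimethyl-6-(2-oxopropyl)-4H-1,3-dioxin-4-one | CC(=O)CC1=CC(=O)OC(C)(C)O1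
F2 | step 3 | 6-(2,4-dioxohenicosyl)-2,2-dimethyl-4H-1,3-dioxin-4-one | CCCCCCCCCCCCCCCCCC(=O)CC(=O)CC1=CC(=O)OC(C)(C)O1
F3 | step 3 | 6-(3-diazo-2,4-dioxohenicosyl)-2,2-dimethyl-4H-1,3-dioxin-4-one | CCCCCCCCCCCCCCCCCC(=O)C(=[N+]=[N-])C(=O)CC1=CC(=O)OC(C)(C)O1
F4 | step 3 | 6-(3-methoxy-2,4-dioxohenicosyl)-2,2-dimethyl-4H-1,3-dioxin-4-one | CCCCCCCCCCCCCCCCCC(=O)C(OC)C(=O)CC1=CC(=O)OC(C)(C)O1
F5 | step 4 | 5-heptadecyl-7-hydroxy-6-methoxy-2,2-dimethyl-4H-1,3-benzodioxin-4-one | CCCCCCCCCCCCCCCCCc1c(OC)c(O)cc2OC(C)(C)OC(=O)c12
F0 | step 6 | none | none
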